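**Plan**
- Retrosynthesis: the hydroxymethyl arm on C3 is traced back to a vinyl group and the benzylic carbinol to an aryl ketone. The oxolane ring is then cut at O1–C5 and C3–C4 in one stroke, giving (2S,3S)-2-ethenyl-3-(3,4,5-trimethoxyphenyl)oxirane and 3,4-dimethoxyphenyl vinyl ketone.
- Enabling feature: in the ring O1–C2–C3–C4–C5, C3 carries a one-carbon arm. O1–C2–C3 can therefore be an alkoxide next to a π-allylpalladium cation, which turns the enolate-type carbon C3 into an acceptor (a polarity reversal). C4–C5 is the C=C of an enone whose carbonyl carbon is the later carbinol carbon.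
- Forward: 3,4,5-trimethoxybenzaldehyde → cinnamyl alcohol → Sharpless epoxide → epoxy aldehyde → vinyl oxirane; veratraldehyde → aryl vinyl ketone; palladium-catalysed formal [3+2] cycloaddition closes the only ring; ketone reduction; ozonolysis/reduction removes the vinyl helper.
- Stereochemistry: C2 comes from the Sharpless epoxidation (L-(+)-tartrate) and is kept through the cycloaddition. C3 and C4 are set relative to C2 in the ring closure (all-trans). The carbinol centre is set by CBS reduction, in the sense the Felkin–Anh model also favours.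

Key step: step 8

Remark: ring locants used throughout are O1, C2 (trimethoxyphenyl), C3 (hydroxymethyl or its precursor), C4 (carbinol arm), C5 (CH2); enone 11 polymerises on storage and is therefore made fresh.

**Step 1**
Reactants: 1 3,4,5-trimethoxybenzaldehyde; 2 triethyl phosphonoacetate
Product: 3 ethyl (E)-3-(3,4,5-trimethoxyphenyl)prop-2-enoate
Conditions: NaH, THF, 0 °C → rt
Reagents that add atoms: none
Why: Horner–Wadsworth–Emmons olefination of an aromatic aldehyde with a stabilised phosphonate anion should give the E-cinnamate.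

**Step 2**
Reactants: 3 ethyl (E)-3-(3,4,5-trimethoxyphenyl)prop-2-enoate
Product: 4 (E)-3-(3,4,5-trimethoxyphenyl)prop-2-en-1-ol
Conditions: iBu2AlH (2.3 equiv), CH2Cl2, −78 °C; aq. Rochelle salt
Reagents that add atoms: none
Why: 1,2-reduction of an α,β-unsaturated ester by diisobutylaluminium hydride at low temperature should give the allylic alcohol without touching the C=C bond.

**Step 3**
Reactants: 4 (E)-3-(3,4,5-trimethoxyphenyl)prop-2-en-1-ol
Product: 5 [(2S,3S)-3-(3,4,5-trimethoxyphenyl)oxiran-2-yl]methanol
Conditions: Ti(OiPr)4 (10 mol %), L-(+)-diethyl tartrate (12 mol %), tBuOOH, 4 Å MS, CH2Cl2, −20 °C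
Reagents that add atoms: tert-butyl hydroperoxide, CC(C)(C)OO
Why: Sharpless asymmetric epoxidation: the titanium tartrate complex delivers the peroxide oxygen to one face of the E-allylic alcohol, and L-(+)-diethyl tartrate should give the (2S,3S)-epoxy alcohol as it does for cinnamyl alcohol, which fixes the benzylic C–O centre that becomes C2.

**Step 4**
Reactants: 5 [(2S,3S)-3-(3,4,5-trimethoxyphenyl)oxiran-2-yl]methanol
Product: 6 (2R,3S)-3-(3,4,5-trimethoxyphenyl)oxirane-2-carbaldehyde
Conditions: SO3·pyridine, DMSO, Et3N, CH2Cl2, 0 °C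
Reagents that add atoms: none
Why: Parikh–Doering oxidation is non-acidic and should give the epoxy aldehyde without opening the aryl oxirane (the descriptor at C2 changes by priority only).

**Step 5**
Reactants: 6 (2R,3S)-3-(3,4,5-trimethoxyphenyl)oxirane-2-carbaldehyde
Product: 7 (2S,3S)-2-ethenyl-3-(3,4,5-trimethoxyphenyl)oxirane
Conditions: Ph3PCH3Br, KHMDS, THF, −78 → 0 °C
Reagents that add atoms: methyltriphenylphosphonium bromide, C[P+](c1ccccc1)(c1ccccc1)c1ccccc1.[Br-]
Why: Wittig methylenation with the salt-free non-stabilised ylide should convert the aldehyde into the vinyl group at low temperature and leave both oxirane stereocentres unchanged.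

**Step 6**
Reactants: 8 3,4-dimethoxybenzaldehyde; 9 vinylmagnesium bromide
Product: 10 1-(3,4-dimethoxyphenyl)prop-2-en-1-ol (racemic)
Conditions: THF, 0 °C; aq. NH4Cl
Reagents that add atoms: none
Why: Grignard addition to an aromatic aldehyde should give the allylic benzylic alcohol, whose stereocentre is removed in the next step.

**Step 7**
Reactants: 10 1-(3,4-dimethoxyphenyl)prop-2-en-1-ol
Product: 11 1-(3,4-dimethoxyphenyl)prop-2-en-1-one
Conditions: MnO2 (activated, excess), CH2Cl2, rt; used at once
Reagents that add atoms: none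
Why: MnO2 oxidises alcohols that are both allylic and benzylic under neutral conditions and should give the aryl vinyl ketone.

**Step 8**
Reactants: 7 (2S,3S)-2-ethenyl-3-(3,4,5-trimethoxyphenyl)oxirane; 11 1-(3,4-dimethoxyphenyl)prop-2-en-1-one
Product: 12 (2R,3R,4R)-4-(3,4-dimethoxybenzoyl)-3-ethenyl-2-(3,4,5-trimethoxyphenyl)oxolane
Conditions: Pd2(dba)3·CHCl3 (2.5 mol %), dppe (6 mol %), THF, 0 °C → rt; 7 added slowly to 11 (1.5 equiv)
Reagents that add atoms: none
Why: Zerovalent palladium ionises the allylic C–O bond of 7 with inversion and gives a zwitterion, a π-allylpalladium cation spanning C3 and the two vinyl carbons next to the benzylic alkoxide O1–C2, whose C2 stereocentre is untouched; O1 adds to the CH2 terminus of enone 11 (oxa-Michael, O1–C5 bond) and the ketone enolate so formed attacks the internal allyl carbon anti to palladium (C3–C4 bond), which releases the catalyst. The closest known reaction type is the palladium-catalysed formal [3+2] cycloaddition of vinyl oxiranes with electron-poor alkenes. The oxolane ring closes in the 5-exo mode at the internal allyl terminus; closure at the CH2 terminus would need a seven-membered ring. C2 is carried over from the epoxide of step 3; C3 is set trans to the C2 aryl group, both because the two inversions at C3 add up to retention of the trans epoxide geometry and because the π-allyl faces can exchange through the unsubstituted terminus and drain through the less crowded trans transition state; C4 is set trans to the vinyl group in the same ring closure and, being α to the ketone, can still settle to the all-trans arrangement. The step needs O-addition to the enone before C–C bond formation, branched allylation, and capture of the zwitterion faster than its 1,2-hydride shift or the oligomerisation of 11; the unhindered and strongly electrophilic vinyl ketone, the five-atom tether and the slow addition of 7 to an excess of 11 under a chelating phosphine should secure this.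

**Step 9**
Reactants: 12 (2R,3R,4R)-4-(3,4-dimethoxybenzoyl)-3-ethenyl-2-(3,4,5-trimethoxyphenyl)oxolane
Product: 13 (2R,3R,4R)-4-[(S)-(3,4-dimethoxyphenyl)(hydroxy)methyl]-3-ethenyl-2-(3,4,5-trimethoxyphenyl)oxolane
Conditions: 2-methyl-CBS-oxazaborolidine (0.2 equiv, whichever enantiomer delivers the (S)-carbinol), catecholborane (1.5 equiv), toluene, −78 → −40 °C
Reagents that add atoms: none
Why: Corey–Bakshi–Shibata reduction with the appropriate oxazaborolidine enantiomer (aryl as the large group) should deliver hydride to the face that gives the (S)-carbinol, the same face the Felkin–Anh model predicts for the (4R) α-centre with C3 as the large group, and catecholborane at low temperature should leave the vinyl group alone.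

**Step 10**
Reactants: 13 (2R,3R,4R)-4-[(S)-(3,4-dimethoxyphenyl)(hydroxy)methyl]-3-ethenyl-2-(3,4,5-trimethoxyphenyl)oxolane
Product: 15 [(2R,3S,4R)-4-[(S)-(3,4-dimethoxyphenyl)(hydroxy)methyl]-2-(3,4,5-trimethoxyphenyl)oxolan-3-yl]methanol (the target), via hydroxy aldehyde 14 (not isolated)
Conditions: O3, CH2Cl2/MeOH, −78 °C (Sudan Red 7B end point); then NaBH4, −78 → 0 °C
Reagents that add atoms: ozone, [O-][O+]=O
Why: Ozonolysis of the terminal alkene, which reacts far faster than the arenes, followed by borohydride reduction of the peroxidic products in the same flask should give the primary alcohol through the aldehyde without leaving time for epimerisation at C3.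

**Compound list**
1 | 3,4,5-trimethoxybenzaldehyde | COc1cc(C=O)cc(OC)c1OC | starting material
2 | triethyl phosphonoacetate | CCOC(=O)CP(=O)(OCC)OCC | starting material
3 | ethyl (E)-3-(3,4,5-trimethoxyphenyl)prop-2-enoate | CCOC(=O)/C=C/c1cc(OC)c(OC)c(OC)c1 | intermediate
4 | (E)-3-(3,4,5-trimethoxyphenyl)prop-2-en-1-ol | OC/C=C/c1cc(OC)c(OC)c(OC)c1 | intermediate
5 | [(2S,3S)-3-(3,4,5-trimethoxyphenyl)oxiran-2-yl]methanol | OC[C@@H]1O[C@H]1c1cc(OC)c(OC)c(OC)c1 | intermediate
6 | (2R,3S)-3-(3,4,5-trimethoxyphenyl)oxirane-2-carbaldehyde | O=C[C@@H]1O[C@H]1c1cc(OC)c(OC)c(OC)c1 | intermediate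
7 | (2S,3S)-2-ethenyl-3-(3,4,5-trimethoxyphenyl)oxirane | C=C[C@@H]1O[C@H]1c1cc(OC)c(OC)c(OC)c1 | intermediate
8 | 3,4-dimethoxybenzaldehyde | COc1ccc(C=O)cc1OC | starting material
9 | vinylmagnesium bromide | C=C[Mg]Br | starting material
10 | 1-(3,4-dimethoxyphenyl)prop-2-en-1-ol (racemic) | C=CC(O)c1ccc(OC)c(OC)c1 | intermediate
11 | 1-(3,4-dimethoxyphenyl)prop-2-en-1-one | C=CC(=O)c1ccc(OC)c(OC)c1 | intermediate
12 | (2R,3R,4R)-4-(3,4-dimethoxybenzoyl)-3-ethenyl-2-(3,4,5-trimethoxyphenyl)oxolane | COc1ccc(C(=O)[C@H]2CO[C@@H](c3cc(OC)c(OC)c(OC)c3)[C@@H]2C=C)cc1OC | intermediate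
13 | (2R,3R,4R)-4-[(S)-(3,4-dimethoxyphenyl)(hydroxy)methyl]-3-ethenyl-2-(3,4,5-trimethoxyphenyl)oxolane | COc1ccc([C@@H](O)[C@H]2CO[C@@H](c3cc(OC)c(OC)c(OC)c3)[C@@H]2C=C)cc1OC | intermediate
14 | (2R,3R,4R)-4-[(S)-(3,4-dimethoxyphenyl)(hydroxy)methyl]-2-(3,4,5-trimethoxyphenyl)oxolane-3-carbaldehyde | COc1ccc([C@@H](O)[C@H]2CO[C@@H](c3cc(OC)c(OC)c(OC)c3)[C@@H]2C=O)cc1OC | intermediate
15 | [(2R,3S,4R)-4-[(S)-(3,4-dimethoxyphenyl)(hydroxy)methyl]-2-(3,4,5-trimethoxyphenyl)oxolan-3-yl]methanol | COc1ccc([C@@H](O)[C@H]2CO[C@@H](c3cc(OC)c(OC)c(OC)c3)[C@@H]2CO)cc1OC | target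

**Step count**
Total: 10 steps. Longest linear sequence: 8 steps (steps 1–5 and 8–10).

**Steps most likely to fail**

Step 8. The zwitterionic π-allylpalladium alkoxide may not be captured fast enough by the singly activated enone. It would then be lost by 1,2-hydride shift to an allyl aryl ketone, by closure to a 2,5-dihydrofuran, or by alkoxide-initiated oligomerisation of 11. The diastereoselectivity of the ring closure at C3/C4 may also be modest. Fallback, setting out from 7: the zwitterion is trapped with the doubly activated acceptor diethyl methylidenemalonate (Pd2(dba)3·CHCl3, dppe, THF, rt), the long-established form of this cycloaddition with a fast oxa-Michael step and a stabilised malonate carbanion for the ring closure. This should give diethyl (2R,3R)-3-ethenyl-2-(3,4,5-trimethoxyphenyl)oxolane-4,4-dicarboxylate F1. Krapcho dealkoxycarbonylation (LiCl, wet DMSO, 150 °C) should then give, after equilibration to the trans ester, ethyl (2R,3R,4R)-3-ethenyl-2-(3,4,5-trimethoxyphenyl)oxolane-4-carboxylate F2. MeNH(OMe)·HCl with iPrMgCl (THF, −20 °C) converts this into the Weinreb amide (2R,3R,4R)-3-ethenyl-N-methoxy-N-methyl-2-(3,4,5-trimethoxyphenyl)oxolane-4-carboxamide F3. Addition of 3,4-dimethoxyphenylmagnesium bromide (THF, 0 °C) comes back to the route at 12.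

Step 9. Hydroboration of the vinyl group by the borane may compete, or catalyst control and the intrinsic facial bias of the α-branched ketone may fail to reinforce each other, so that both carbinol epimers form. Fallback, setting out from 12: the alkene is cleaved first (O3, CH2Cl2, −78 °C; PPh3) to the keto aldehyde (2R,3R,4R)-4-(3,4-dimethoxybenzoyl)-2-(3,4,5-trimethoxyphenyl)oxolane-3-carbaldehyde F4. Both carbonyl groups are then reduced with Zn(BH4)2 (Et2O, −20 °C), the ketone under chelation control through O1 (a six-membered zinc chelate that exposes the face anti to C3, the same sense as the Felkin–Anh model). This comes back to the route directly at 15.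

Step 10. Ozone may attack the two electron-rich arenes or the benzylic C–H bonds. The intermediate aldehyde may also epimerise at C3, driven by closure of a cis-fused lactol with the free carbinol hydroxyl, before it is reduced. Fallback, setting out from 13: the carbinol is silylated (TBSCl, imidazole, DMF) to (2R,3R,4R)-4-[(S)-(tert-butyldimethylsilyloxy)(3,4-dimethoxyphenyl)methyl]-3-ethenyl-2-(3,4,5-trimethoxyphenyl)oxolane F5. The vinyl group is cleaved without ozone by OsO4 (cat.), NaIO4 and 2,6-lutidine (dioxane/H2O, rt) to (2R,3R,4R)-4-[(S)-(tert-butyldimethylsilyloxy)(3,4-dimethoxyphenyl)methyl]-2-(3,4,5-trimethoxyphenyl)oxolane-3-carbaldehyde F6, which can no longer form a lactol. NaBH4 (MeOH, 0 °C) gives [(2R,3S,4R)-4-[(S)-(tert-butyldimethylsilyloxy)(3,4-dimethoxyphenyl)methyl]-2-(3,4,5-trimethoxyphenyl)oxolan-3-yl]methanol F7. Bu4NF (THF, rt) comes back to the route at 15.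

**Further compounds**
F1 | step 8 | diethyl (2R,3R)-3-ethenyl-2-(3,4,5-trimethoxyphenyl)oxolane-4,4-dicarboxylate | CCOC(=O)C1(C(=O)OCC)CO[C@@H](c2cc(OC)c(OC)c(OC)c2)[C@@H]1C=C
F2 | step 8 | ethyl (2R,3R,4R)-3-ethenyl-2-(3,4,5-trimethoxyphenyl)oxolane-4-carboxylate | CCOC(=O)[C@H]1CO[C@@H](c2cc(OC)c(OC)c(OC)c2)[C@@H]1C=C
F3 | step 8 | (2R,3R,4R)-3-ethenyl-N-methoxy-N-methyl-2-(3,4,5-trimethoxyphenyl)oxolane-4-carboxamide | CON(C)C(=O)[C@H]1CO[C@@H](c2cc(OC)c(OC)c(OC)c2)[C@@H]1C=C
F4 | step 9 | (2R,3R,4R)-4-(3,4-dimethoxybenzoyl)-2-(3,4,5-trimethoxyphenyl)oxolane-3-carbaldehyde | COc1ccc(C(=O)[C@H]2CO[C@@H](c3cc(OC)c(OC)c(OC)c3)[C@@H]2C=O)cc1OC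
F5 | step 10 | (2R,3R,4R)-4-[(S)-(tert-butyldimethylsilyloxy)(3,4-dimethoxyphenyl)methyl]-3-ethenyl-2-(3,4,5-trimethoxyphenyl)oxolane | COc1ccc([C@@H](O[Si](C)(C)C(C)(C)C)[C@H]2CO[C@@H](c3cc(OC)c(OC)c(OC)c3)[C@@H]2C=C)cc1OC
F6 | step 10 | (2R,3R,4R)-4-[(S)-(tert-butyldimethylsilyloxy)(3,4-dimethoxyphenyl)methyl]-2-(3,4,5-trimethoxyphenyl)oxolane-3-carbaldehyde | COc1ccc([C@@H](O[Si](C)(C)C(C)(C)C)[C@H]2CO[C@@H](c3cc(OC)c(OC)c(OC)c3)[C@@H]2C=O)cc1OC
F7 | step 10 | [(2R,3S,4R)-4-[(S)-(tert-butyldimethylsilyloxy)(3,4-dimethoxyphenyl)methyl]-2-(3,4,5-trimethoxyphenyl)oxolan-3-yl]methanol | COc1ccc([C@@H](O[Si](C)(C)C(C)(C)C)[C@H]2CO[C@@H](c3cc(OC)c(OC)c(OC)c3)[C@@H]2CO)cc1OC
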